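Assumptions: atom labels (C1–C20) follow ent‑kaurane numbering. A two‑stage operation run without isolating the intermediate (silyl enol ether, Mannich base, lactol) counts as one step.

## Retrosynthetic overview
1. Target ⇐ exo‑face hydrogenation of a 16‑methylene‑Δ11 enone ⇐ α‑methylenation ⇐ Pd(II) cycloalkenylation of a C8 methyl ketone onto Δ12 (forms C13–C16, ring D).
2. THF acetal and the C4 quaternary centre ⇐ photochemical addition of the hydroxymethyl radical from MeOH to a tetrasubstituted enal, then acetalisation (forms C4–C19).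
3. Ring C, quaternary C8 and C9 ⇐ Diels–Alder reaction of butadiene with a spiro 3‑acetyl‑5,6‑dihydropyran‑2‑one.
4. δ‑Lactone ⇐ acetylketene acylation and intramolecular Knoevenagel condensation of a β‑hydroxy aldehyde. The enal ⇐ enone → enol triflate → formylation.
5. C10 ⇐ two α′‑alkylations of (S)‑carvone anti to its isopropenyl group, which is then excised. Ring order: A (bought) → lactone → C → THF → D.

## Route

**Step 1**
Reactants: 1 (S)‑(+)‑carvone; 2 (triisopropylsiloxy)methyl chloride (TOM‑Cl)
Product: 3 (5S,6S)‑2‑methyl‑5‑isopropenyl‑6‑[(TIPSO)methyl]cyclohex‑2‑enone (CH2OTIPS trans to isopropenyl)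
Conditions: LDA, THF, −78 °C; then 2, −78 → −20 °C
Reagents that add atoms: TOM‑Cl, ClCO[Si](C(C)C)(C(C)C)C(C)C
Why: This is a kinetic α′‑enolate alkylation of the cross‑conjugated enolate that installs C20, entering anti to the isopropenyl group, and the new centre is re‑enolised in step 2.

**Step 2**
Reactants: 3; 4 trimethyl orthoformate
Product: 5 (5R,6R)‑6‑(dimethoxymethyl)‑2‑methyl‑5‑isopropenyl‑6‑[(TIPSO)methyl]cyclohex‑2‑enone (acetal trans, CH2OTIPS cis to isopropenyl)
Conditions: LDA, TMSCl, THF, −78 °C; then 4, BF3·OEt2, CH2Cl2, −78 °C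
Reagents that add atoms: trimethyl orthoformate, COC(OC)OC
Why: In this Mukaiyama‑type alkylation of the silyl dienol ether, the small dimethoxycarbenium ion attacks anti to the adjacent isopropenyl group and sets quaternary C10.

**Step 3**
Reactants: 5
Product: 6 (6R)‑6‑(dimethoxymethyl)‑2‑methyl‑6‑[(TIPSO)methyl]cyclohex‑2‑enone
Conditions: O3, MeOH, −78 °C; then FeSO4·7H2O, PhSH, −78 °C → rt
Reagents that add atoms: none
Why: In this hydrodealkenylative fragmentation (Criegee α‑methoxy hydroperoxide, Fe(II) alkoxy radical, β‑scission, thiol H‑transfer), only the electron‑rich isopropenyl alkene is ozonised and C10 is untouched.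

**Step 4**
Reactants: 6; 7 Comins' reagent
Product: 8 (6S)‑6‑(dimethoxymethyl)‑2‑methyl‑6‑[(TIPSO)methyl]cyclohex‑1‑enyl triflate
Conditions: L‑Selectride, THF, −78 °C; then 7, −78 → 0 °C
Reagents that add atoms: Comins' reagent, ClC1=CN=C(N(S(=O)(=O)C(F)(F)F)S(=O)(=O)C(F)(F)F)C=C1
Why: Conjugate reduction gives the regiodefined tetrasubstituted enolate, which is trapped as the C5=C4 enol triflate.

**Step 5**
Reactants: 8
Product: 9 (6S)‑6‑formyl‑6‑(hydroxymethyl)‑2‑methylcyclohex‑1‑enyl triflate
Conditions: 48 % aq HF, MeCN, 0 °C → rt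
Reagents that add atoms: water, O
Why: Acidic desilylation and acetal hydrolysis occur in one pot, and neither the vinyl triflate nor the non‑enolisable C10 centre is affected.

**Step 6**
Reactants: 9; 10 2,2,6‑trimethyl‑4H‑1,3‑dioxin‑4‑one
Product: 11 spiro lactone: 3‑acetyl‑5,6‑dihydropyran‑2‑one (O–C20H2–C10–C9H=C8(Ac)–C7=O) spiro at C10 to the 2‑methyl‑1‑triflyloxycyclohexene ring
Conditions: 10, toluene, 110 °C; then piperidine/AcOH (10 mol %), 4 Å MS, 60 °C
Reagents that add atoms: 2,2,6‑trimethyl‑4H‑1,3‑dioxin‑4‑one, CC1=CC(=O)OC(C)(C)O1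
Why: Retro‑[4+2] releases acetylketene, which acylates the C20 hydroxyl, and an intramolecular Knoevenagel condensation with the C9 aldehyde closes the six‑membered lactone.

**Step 7**
Reactants: 11; 12 buta‑1,3‑diene
Product: 13 cis‑fused Diels–Alder adduct (C8 bears acetyl, C9–H, Δ12 alkene; C8, C9 and C10 configured as in the target)
Conditions: 12 (excess), SnCl4, CH2Cl2, −40 → 0 °C
Reagents that add atoms: buta‑1,3‑diene, C=CC=C
Why: In this Lewis‑acid‑chelated Diels–Alder reaction of a doubly activated alkylidene β‑keto lactone, the diene adds suprafacially to the face anti to the bulkier pseudoaxial C5(OTf) arm of C10 and sets C8 and C9.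

**Step 8**
Reactants: 13; 14 carbon monoxide
Product: 15 tetrasubstituted enal (C6HO on C5, C5=C4–CH3), otherwise as 13
Conditions: Pd(OAc)2, dppp, CO (1 atm), Et3SiH, Et3N, DMF, 70 °C
Reagents that add atoms: carbon monoxide, [C-]#[O+]
Why: Pd(0) reductive carbonylation (formylation) of the vinyl triflate tolerates the ketone, the lactone and the isolated alkene.

**Step 9 (key step)**
Reactants: 15; 16 methanol
Product: 17 cis‑fused methyl acetal (C6(OMe)–O–C19H2–C4), with C4, C5 and C6 as in the target; C8 acetyl and Δ12 retained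
Conditions: [Ir(dF(CF3)ppy)2(dtbbpy)]PF6 (1 mol %), quinuclidine (10 mol %), Bu4NH2PO4 (25 mol %), MeOH/MeCN, 450 nm LEDs, rt; then CSA, MeOH, rt
Reagents that add atoms: methanol (2 equiv), CO
Why: Proposed new method: the quinuclidinium radical cation abstracts the phosphate‑activated α‑C–H of MeOH; the small nucleophilic •CH2OH adds at C4 of the enal on the face anti to pseudoaxial C9 (syn to C20) to form the C4–C19 bond and the quaternary centre; Ir(II) reduces the α‑formyl radical; acid then equilibrates C5 through the enol, and only the epimer with C6 cis to C19 closes to the cis‑fused lactol, which takes up MeOH on the convex face (OMe trans to C10); the closest known reaction is the photoredox/HAT Giese addition of α‑hydroxyalkyl radicals to acrylates and enones (lactone synthesis), which has not been shown for tetrasubstituted enals or with in‑situ acetal capture.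

**Step 10**
Reactants: 17
Product: 18 bicyclo[3.2.1]octenone (C13–C16 bond, C15=O, C16H2, Δ11)
Conditions: LiHMDS, TMSCl, THF, −78 °C; crude enol silane, Pd(OAc)2 (1.1 equiv), MeCN, rt
Reagents that add atoms: none
Why: In this Saegusa–Ito‑type Pd(II) cycloalkenylation of a 2‑siloxy‑1,5‑diene, the C16–Pd enolate has no β‑hydrogen, inserts 5‑exo into Δ12 and eliminates toward C11, and the bridge geometry fixes C13.

**Step 11**
Reactants: 18; 19 Eschenmoser's salt
Product: 20 16‑methylene‑15‑one (exocyclic enone), Δ11 retained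
Conditions: LiHMDS, THF, −78 °C; 19; then MeI; aq NaHCO3
Reagents that add atoms: Eschenmoser's salt, C=[N+](C)C.[I-]
Why: Mannich α‑methylenation occurs at C16, the only enolisable position because C8 is quaternary.

**Step 12**
Reactants: 20
Product: 21 ludongnin I
Conditions: H2 (1 atm), 10 % Pd/C, EtOAc, rt
Reagents that add atoms: none
Why: Heterogeneous hydrogenation saturates Δ11 and delivers H to C16 from the open exo face (the C14 side), which places C17 endo (16R), and no acid or base follows that could epimerise it.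

## Compound list
1 | (S)‑(+)‑carvone | CC1=CC[C@@H](CC1=O)C(C)=C | starting material
2 | TOM‑Cl | ClCO[Si](C(C)C)(C(C)C)C(C)C | starting material
3 | 6‑(TIPSO‑methyl)carvone (trans) | CC1=CC[C@H](C(C)=C)[C@@H](CO[Si](C(C)C)(C(C)C)C(C)C)C1=O | intermediate
4 | trimethyl orthoformate | COC(OC)OC | starting material
5 | 6,6‑disubstituted carvone | CC1=CC[C@H](C(C)=C)[C@@](CO[Si](C(C)C)(C(C)C)C(C)C)(C(OC)OC)C1=O | intermediate
6 | dealkenylated enone | CC1=CCC[C@@](CO[Si](C(C)C)(C(C)C)C(C)C)(C(OC)OC)C1=O | intermediate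
7 | Comins' reagent | ClC1=CN=C(N(S(=O)(=O)C(F)(F)F)S(=O)(=O)C(F)(F)F)C=C1 | starting material
8 | enol triflate | CC1=C(OS(=O)(=O)C(F)(F)F)[C@](CO[Si](C(C)C)(C(C)C)C(C)C)(C(OC)OC)CCC1 | intermediate
9 | hydroxy aldehyde | CC1=C(OS(=O)(=O)C(F)(F)F)[C@](CO)(C=O)CCC1 | intermediate
10 | 2,2,6‑trimethyl‑1,3‑dioxin‑4‑one | CC1=CC(=O)OC(C)(C)O1 | starting material
11 | spiro 3‑acetyl dihydropyranone | CC1=C(OS(=O)(=O)C(F)(F)F)[C@@]2(COC(=O)C(C(C)=O)=C2)CCC1 | intermediate
12 | buta‑1,3‑diene | C=CC=C | starting material
13 | Diels–Alder adduct | CC1=C(OS(=O)(=O)C(F)(F)F)[C@@]2(COC(=O)[C@@]3(C(C)=O)CC=CC[C@H]32)CCC1 | intermediate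
14 | carbon monoxide | [C-]#[O+] | starting material
15 | enal | CC1=C(C=O)[C@@]2(COC(=O)[C@@]3(C(C)=O)CC=CC[C@H]32)CCC1 | intermediate
16 | methanol | CO | starting material
17 | THF methyl acetal | CO[C@H]1OC[C@]2(C)CCC[C@]3(COC(=O)[C@@]4(C(C)=O)CC=CC[C@H]43)[C@H]12 | intermediate
18 | bicyclo[3.2.1]octenone | CO[C@H]1OC[C@]2(C)CCC[C@]3(COC(=O)[C@@]45C[C@@H](C=C[C@H]43)CC5=O)[C@H]12 | intermediate
19 | Eschenmoser's salt | C=[N+](C)C.[I-] | starting material
20 | exocyclic enone | CO[C@H]1OC[C@]2(C)CCC[C@]3(COC(=O)[C@@]45C[C@@H](C=C[C@H]43)C(=C)C5=O)[C@H]12 | intermediate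
21 | ludongnin I | CO[C@H]1OC[C@]2(C)CCC[C@]3(COC(=O)[C@@]45C[C@@H](CC[C@H]43)[C@@H](C)C5=O)[C@H]12 | target

## Summary
Total steps: 12. Longest linear sequence: 12 (from (S)‑carvone).

Steps most likely to fail:
1. **Step 9 (new step).** The hindered, twisted enal may react too slowly with •CH2OH, or the aldehyde may be reduced. Fallback (known chemistry, polar instead of radical): TMSCl‑accelerated conjugate addition of a (PhMe2SiCH2) cuprate to 15, Fleming–Tamao oxidation to the C19 alcohol, then CSA/MeOH acetalisation.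
2. **Step 7.** C9 is neopentyl, so reactivity and facial selectivity are uncertain.
3. **Step 10.** The cyclisation may go 6‑endo to the bicyclo[2.2.2] isomer or stall. Fallback (carbene route): detrifluoroacetylative diazo transfer on 17 to the terminal α‑diazoketone, Cu‑catalysed cyclopropanation of Δ12, and SmI2 reductive opening of the C12–C16 bond, followed by steps 11 and 12.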